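Does the flask charged with 49 mM still move at 2.5 d, and where does it stand then?

| flask | substrate | remark | time |
|---|---|---|---|
| Sunday's | 24 mM | run made earlier |  |
| Saturday's | 98 mM | run made earlier |  |
| flask | 49 mM |  | 2.5 d |

| run | time / h | substrate / % | target / % |
|---|---|---|---|
| Sunday's | 3.00 | 11.2 | 36.0 |
| Sunday's | 6.00 | 11.1 | 34.9 |
| Sunday's | 15.0 | 10.6 | 33.5 |
| Sunday's | 40.0 | 10.6 | 33.7 |
| Saturday's | 10.0 | 11.3 | 33.7 |
| Saturday's | 20.0 | 11.2 | 33.0 |
| Saturday's | 25.0 | 10.8 | 33.3 |
| Saturday's | 40.0 | 10.9 | 32.9 |

(scatter of a reading: 0.3 percentage points)

- why nothing more happens at 2.5 d, or that something still does (forward and back rates have come level / it is still moving / all of the substrate has reacted)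
- part of the substrate gone at 2.5 d
- the target standing at 2.5 d, as a percentage of the substrate charged

- the earlier runs were read with a standard deviation of 0.3 percentage points
- steps thought possible: substrate <-> target; substrate <-> isomer of the product; substrate <-> third isomer; substrate <-> dormant form
- what has gone from substrate into another species counts as reacted, even if it can come back
- the reaction counts as stopped when no species that holds the substrate changes by six tenths of a point or more over the second half of the time

In Sunday's run substrate reads 10.6% at 15.0 h and 10.6% at 40.0 h, while target goes from 33.5% to 33.7%. These changes lie within the scatter of 0.3 percentage points, so 15.0 h serves as a quiet time. The value 4.00 is the asked time over that quiet time, here called the stillness number: it counts how many quiet times fit into the flask's time. The second half of the time starts at half the asked time, so a number above 2 puts that half past the quiet time. In powers of ten, the flask stands at 0.602 against 0.301, so by the readings of substrate and target, the two species that were read, it should count as stopped.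

The number holds no concentration, so it says that the flask stops but not at what level. The level comes from the runs. Saturday's charge is 4.08 times Sunday's, yet its last readings are 10.9% substrate and 32.9% target, against 10.6% and 33.7%. The flask's charge lies between the two.

The forecast says forward and back rates have come level, with 89.3% gone and 33.3% target, on the grounds that “After 15–20 h, the changes are within the 0.3-point reading noise”.

The flask gives forward and back rates have come level, with 89.2% gone and 33.3% target.

    substrate ⇌ target (K = 3.10, k = 0.0258 /s)
    substrate ⇌ isomer of the product (K = 2.20, k = 0.00108 /s)
    substrate ⇌ third isomer (K = 1.20, k = 0.00149 /s)
    substrate ⇌ dormant form (K = 1.80, k = 1.21 × 10⁻⁴ /s)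

In this flask the turning of substrate into dormant form has half of its turnover up to 2.5 d done by 0.0874 d, much earlier than the asked time, and >99.9% of that turnover is done by 1.25 d, where the second half of the time begins at a stillness number of 4.00. The neighbour charged with 29 mM has the same stillness number, its time being held, and stands with 89.2% gone and 33.3% target.

The runs are simulated for substances that don't exist, noise included.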